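**Retrosynthetic overview**
1. Target ⇐ 4-methoxybenzoylation of the only secondary hydroxyl (C7) of a 3a,6,7-triol ⇐ ketohydroxylation and alkoxide-directed reduction of a C6=C7 alkene in a cis-fused hydroazulene (sets C6 and C7).
2. C6=C7 alkene ⇐ Julia–Lythgoe elimination of a β-acetoxy sulfone ⇐ closure of the C8–C8a bond by a hydrogen-atom-transfer-initiated 7-endo radical conjugate addition; the seven-membered ring is formed last.
3. Enabling feature: the quaternary carbon C8a (CH3) is bonded directly to the ring-fusion carbinol C3a, so a 2-methylcyclopent-2-en-1-ol (C1=C8a alkene in the five-membered ring) gives the tertiary C8a radical on Markovnikov H-atom transfer, and the oxygenated C7 next to C8 can carry a sulfonyl group that makes a C7=C8 alkene the acceptor.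
4. Cyclization precursor ⇐ α-sulfonylvinyl anion + methyl ketone ⇐ Wacker oxidation ⇐ butenylcerium 1,2-addition anti to the isopropyl group (sets C3a) to (R)-5-isopropyl-2-methylcyclopent-2-enone.
5. Enone (five-membered ring, formed first) ⇐ ring-closing metathesis of a dienone from an Evans allylation (sets C3).

Key step: step 9

Remark: hydroazulene numbering (C1–C3, C3a, C4–C8, C8a) is used for all bicyclic compounds; the two stereocentres created without control on the way to the key step and in it (C6, C7) are carried as mixtures because step 11 removes them.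

Step 1
Reactants: 1 (R)-4-benzyl-1,3-oxazolidin-2-one; 2 3-methylbutanoyl chloride
Product: 3 (R)-4-benzyl-3-(3-methylbutanoyl)-1,3-oxazolidin-2-one
Conditions: n-BuLi, THF, −78 °C; then 2, −78 → 0 °C
Reagents that add atoms: none
Why: N-acylation of the lithiated oxazolidinone attaches the Evans auxiliary; no stereocentre is formed.

Step 2
Reactants: 3 (R)-4-benzyl-3-(3-methylbutanoyl)-1,3-oxazolidin-2-one; 4 allyl bromide
Product: 5 (R)-4-benzyl-3-[(2R)-2-(propan-2-yl)pent-4-enoyl]-1,3-oxazolidin-2-one
Conditions: NaN(SiMe3)2, THF, −78 °C; then 4, −78 → −40 °C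
Reagents that add atoms: none
Why: Evans asymmetric alkylation: the chelated Z-enolate is allylated on the face opposite the benzyl group, which sets the (2R) centre that becomes C3 of the target.

Step 3
Reactants: 5 (R)-4-benzyl-3-[(2R)-2-(propan-2-yl)pent-4-enoyl]-1,3-oxazolidin-2-one; 6 N,O-dimethylhydroxylamine hydrochloride
Product: 7 (2R)-N-methoxy-N-methyl-2-(propan-2-yl)pent-4-enamide
Conditions: AlMe3, CH2Cl2, 0 °C → rt; dilute HCl work-up
Reagents that add atoms: none
Why: Aluminium-amide transamination of the imide gives the Weinreb amide and releases the auxiliary; the α-centre is not touched.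

Step 4
Reactants: 7 (2R)-N-methoxy-N-methyl-2-(propan-2-yl)pent-4-enamide; 8 isopropenylmagnesium bromide
Product: 9 (4R)-2-methyl-4-(propan-2-yl)hepta-1,6-dien-3-one
Conditions: THF, 0 °C; dilute HCl work-up
Reagents that add atoms: none
Why: Weinreb ketone synthesis: the chelated tetrahedral adduct survives until work-up, so there is no over-addition and no enolization of the α-centre.

Step 5
Reactants: 9 (4R)-2-methyl-4-(propan-2-yl)hepta-1,6-dien-3-one
Product: 10 (5R)-2-methyl-5-(propan-2-yl)cyclopent-2-en-1-one
Conditions: second-generation Grubbs catalyst (5 mol %), CH2Cl2, 40 °C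
Reagents that add atoms: none
Why: Ring-closing metathesis between the isopropenyl ketone and the terminal alkene closes the five-membered ring, driven by loss of ethene; the stereocentre is not involved.

Step 6
Reactants: 10 (5R)-2-methyl-5-(propan-2-yl)cyclopent-2-en-1-one; 11 but-3-en-1-ylmagnesium bromide
Product: 12 (1S,5R)-1-(but-3-en-1-yl)-2-methyl-5-(propan-2-yl)cyclopent-2-en-1-ol (hydroxyl cis to isopropyl)
Conditions: anhydrous CeCl3, 11, THF, −78 °C; then 10, −78 °C; H2O
Reagents that add atoms: none
Why: Organocerium 1,2-addition avoids enolization (which would racemize C5) and attacks the carbonyl anti to the neighbouring isopropyl group, so the new carbinol (later C3a) carries its hydroxyl cis to isopropyl.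

Step 7
Reactants: 12 (1S,5R)-1-(but-3-en-1-yl)-2-methyl-5-(propan-2-yl)cyclopent-2-en-1-ol
Product: 13 4-[(1S,5R)-1-hydroxy-2-methyl-5-(propan-2-yl)cyclopent-2-en-1-yl]butan-2-one (in equilibrium with its cyclic hemiketal)
Conditions: PdCl2 (10 mol %), CuCl (20 mol %), O2 (1 atm), DMF/H2O 7:1, rt
Reagents that add atoms: water, O
Why: Tsuji–Wacker oxidation converts the terminal alkene into the methyl ketone while the trisubstituted ring alkene is inert; oxypalladation by the tertiary hydroxyl would hydrolyse to the same product.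

Step 8
Reactants: 13 4-[(1S,5R)-1-hydroxy-2-methyl-5-(propan-2-yl)cyclopent-2-en-1-yl]butan-2-one; 14 phenyl vinyl sulfone
Product: 15 (1S,5R)-1-[3-hydroxy-3-methyl-4-(phenylsulfonyl)pent-4-en-1-yl]-2-methyl-5-(propan-2-yl)cyclopent-2-en-1-ol (both epimers at the side-chain carbinol)
Conditions: 14, MeLi, THF, −95 °C; then lithium alkoxide of 13 (13 + MeLi, THF, −78 °C), −95 → −78 °C; H2O
Reagents that add atoms: none
Why: Carbonyl addition of the α-lithiated vinyl sulfone to the ketone gives the Morita–Baylis–Hillman-type tertiary alcohol; the new carbinol centre is not controlled and is erased in step 11.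

Step 9
Reactants: 15 (1S,5R)-1-[3-hydroxy-3-methyl-4-(phenylsulfonyl)pent-4-en-1-yl]-2-methyl-5-(propan-2-yl)cyclopent-2-en-1-ol
Product: 16 (3R,3aS,8aR)-6,8a-dimethyl-7-(phenylsulfonyl)-3-(propan-2-yl)decahydroazulene-3a,6-diol (cis-fused; mixture at C6 and C7)
Conditions: Fe(acac)3 (30 mol %), PhSiH3 (slow addition), EtOH/ethylene glycol 5:1, 0.01 M, 60 °C
Reagents that add atoms: none
Why: An iron hydride formed from Fe(acac)3 and PhSiH3 transfers a hydrogen atom to the CH carbon of the electron-rich ring alkene (Markovnikov), and the resulting tertiary C8a radical adds to the unsubstituted terminus (future C8) of the electron-poor 1-sulfonylvinyl group, after which the α-sulfonyl radical is reduced and protonated. The closest known reaction type is the hydrogen-atom-transfer-initiated reductive olefin coupling (Giese-type radical conjugate addition), here run intramolecularly. The seven-membered ring closes in the 7-endo-trig mode, because the 6-exo alternative would need a nucleophilic tertiary radical to attack the fully substituted, sulfonyl-bearing alkene carbon against both polarity and sterics. The new quaternary stereocentre C8a is controlled by the adjacent carbinol C3a: the tether leaves C3a on the face opposite the hydroxyl and isopropyl groups, so bond formation on that face should give the cis-fused bicycle with methyl and hydroxyl syn. The step needs H-atom transfer to the ring alkene only, which the opposite electronic character of the two alkenes secures, and ring closure faster than a second H-atom transfer, which high dilution, slow silane addition and the fully substituted tether carbons (C3a, C6) favour. The centres formed at C6 and C7 need no control since step 11 removes them.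

Step 10
Reactants: 16 (3R,3aS,8aR)-6,8a-dimethyl-7-(phenylsulfonyl)-3-(propan-2-yl)decahydroazulene-3a,6-diol
Product: 17 (3R,3aS,8aR)-6,8a-dimethyl-7-(phenylsulfonyl)-3-(propan-2-yl)decahydroazulene-3a,6-diyl diacetate (mixture at C6 and C7)
Conditions: Ac2O, Sc(OTf)3 (2 mol %), MeCN, −20 °C
Reagents that add atoms: acetic anhydride, CC(=O)OC(C)=O
Why: Lewis-acid-catalysed acetylation esterifies both hindered tertiary hydroxyls without base, which avoids retro-addition of the β-hydroxy sulfone; the C6 acetate is the leaving group for step 11 and the C3a acetate serves as protection until step 13.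

Step 11
Reactants: 17 (3R,3aS,8aR)-6,8a-dimethyl-7-(phenylsulfonyl)-3-(propan-2-yl)decahydroazulene-3a,6-diyl diacetate
Product: 18 (3R,3aS,8aR)-6,8a-dimethyl-3-(propan-2-yl)-2,3,4,5,8,8a-hexahydroazulen-3a(1H)-yl acetate
Conditions: Na(Hg) (6 % Na), Na2HPO4, THF/MeOH, −20 °C
Reagents that add atoms: none
Why: Julia–Lythgoe reductive elimination removes sulfinate from C7 and acetate from C6; all diastereomers converge on the endocyclic (necessarily Z) C6=C7 alkene, whose position is fixed by the sulfone.

Step 12
Reactants: 18 (3R,3aS,8aR)-6,8a-dimethyl-3-(propan-2-yl)-2,3,4,5,8,8a-hexahydroazulen-3a(1H)-yl acetate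
Product: 19 (3R,3aS,6R,8aR)-6-hydroxy-6,8a-dimethyl-7-oxo-3-(propan-2-yl)octahydroazulen-3a(1H)-yl acetate
Conditions: RuCl3 (1 mol %), KHSO5 (Oxone), NaHCO3, EtOAc/MeCN/H2O, rt
Reagents that add atoms: potassium peroxymonosulfate (KHSO5), [K+].[O-]S(=O)(=O)OO
Why: RuO4-catalysed ketohydroxylation of the trisubstituted alkene: [3+2] addition on the face opposite the angular methyl and acetoxy groups, then oxidation of the secondary carbon, should give the tertiary 6-hydroxyl (6R) and the C7 ketone in one operation.

Step 13
Reactants: 19 (3R,3aS,6R,8aR)-6-hydroxy-6,8a-dimethyl-7-oxo-3-(propan-2-yl)octahydroazulen-3a(1H)-yl acetate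
Product: 20 (3R,3aS,6R,7R,8aR)-6,8a-dimethyl-3-(propan-2-yl)decahydroazulene-3a,6,7-triol
Conditions: LiAlH4, THF, 0 °C; then H2O, aq. NaOH
Reagents that add atoms: none
Why: Hydride reduction of the α-hydroxy ketone: hydride is delivered from the face of the C6 alkoxyaluminate (also the face away from the C6 and angular methyl groups), giving the trans 6,7-diol (7R), and the tertiary acetate is cleaved reductively in the same operation.

Step 14
Reactants: 20 (3R,3aS,6R,7R,8aR)-6,8a-dimethyl-3-(propan-2-yl)decahydroazulene-3a,6,7-triol; 21 4-methoxybenzoyl chloride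
Product: 22 (3R,3aS,6R,7R,8aR)-3a,6-dihydroxy-6,8a-dimethyl-3-(propan-2-yl)decahydroazulen-7-yl 4-methoxybenzoate (CNP0244624.1)
Conditions: pyridine, DMAP (cat.), CH2Cl2, 0 °C → rt
Reagents that add atoms: none
Why: DMAP-catalysed acylation; only the secondary C7 hydroxyl reacts, the two tertiary hydroxyls are inert under these conditions.

**Compound list**
1 | (R)-4-benzyl-1,3-oxazolidin-2-one | O=C1N[C@H](Cc2ccccc2)CO1 | starting material
2 | 3-methylbutanoyl chloride | CC(C)CC(Cl)=O | starting material
3 | (R)-4-benzyl-3-(3-methylbutanoyl)-1,3-oxazolidin-2-one | CC(C)CC(=O)N1[C@H](Cc2ccccc2)COC1=O | intermediate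
4 | allyl bromide | C=CCBr | starting material
5 | (R)-4-benzyl-3-[(2R)-2-(propan-2-yl)pent-4-enoyl]-1,3-oxazolidin-2-one | C=CC[C@H](C(C)C)C(=O)N1[C@H](Cc2ccccc2)COC1=O | intermediate
6 | N,O-dimethylhydroxylamine hydrochloride | CNOC.Cl | starting material
7 | (2R)-N-methoxy-N-methyl-2-(propan-2-yl)pent-4-enamide | C=CC[C@H](C(C)C)C(=O)N(C)OC | intermediate
8 | isopropenylmagnesium bromide | CC(=C)[Mg]Br | starting material
9 | (4R)-2-methyl-4-(propan-2-yl)hepta-1,6-dien-3-one | C=CC[C@H](C(C)C)C(=O)C(C)=C | intermediate
10 | (5R)-2-methyl-5-(propan-2-yl)cyclopent-2-en-1-one | CC1=CC[C@H](C(C)C)C1=O | intermediate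
11 | but-3-en-1-ylmagnesium bromide | C=CCC[Mg]Br | starting material
12 | (1S,5R)-1-(but-3-en-1-yl)-2-methyl-5-(propan-2-yl)cyclopent-2-en-1-ol | CC1=CC[C@H](C(C)C)[C@@]1(O)CCC=C | intermediate
13 | 4-[(1S,5R)-1-hydroxy-2-methyl-5-(propan-2-yl)cyclopent-2-en-1-yl]butan-2-one | CC1=CC[C@H](C(C)C)[C@@]1(O)CCC(C)=O | intermediate
14 | phenyl vinyl sulfone | C=CS(=O)(=O)c1ccccc1 | starting material
15 | (1S,5R)-1-[3-hydroxy-3-methyl-4-(phenylsulfonyl)pent-4-en-1-yl]-2-methyl-5-(propan-2-yl)cyclopent-2-en-1-ol (both side-chain epimers) | CC1=CC[C@H](C(C)C)[C@@]1(O)CCC(C)(O)C(=C)S(=O)(=O)c1ccccc1 | intermediate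
16 | (3R,3aS,8aR)-6,8a-dimethyl-7-(phenylsulfonyl)-3-(propan-2-yl)decahydroazulene-3a,6-diol (mixture at C6, C7) | O=S(=O)(c1ccccc1)C1C[C@@]2(C)CC[C@H](C(C)C)[C@@]2(O)CCC1(C)O | intermediate
17 | (3R,3aS,8aR)-6,8a-dimethyl-7-(phenylsulfonyl)-3-(propan-2-yl)decahydroazulene-3a,6-diyl diacetate (mixture at C6, C7) | O=S(=O)(c1ccccc1)C1C[C@@]2(C)CC[C@H](C(C)C)[C@@]2(OC(C)=O)CCC1(C)OC(C)=O | intermediate
18 | (3R,3aS,8aR)-6,8a-dimethyl-3-(propan-2-yl)-2,3,4,5,8,8a-hexahydroazulen-3a(1H)-yl acetate | CC1=CC[C@@]2(C)CC[C@H](C(C)C)[C@@]2(OC(C)=O)CC1 | intermediate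
19 | (3R,3aS,6R,8aR)-6-hydroxy-6,8a-dimethyl-7-oxo-3-(propan-2-yl)octahydroazulen-3a(1H)-yl acetate | O=C1C[C@@]2(C)CC[C@H](C(C)C)[C@@]2(OC(C)=O)CC[C@@]1(C)O | intermediate
20 | (3R,3aS,6R,7R,8aR)-6,8a-dimethyl-3-(propan-2-yl)decahydroazulene-3a,6,7-triol | O[C@@H]1C[C@@]2(C)CC[C@H](C(C)C)[C@@]2(O)CC[C@@]1(C)O | intermediate
21 | 4-methoxybenzoyl chloride | COc1ccc(C(Cl)=O)cc1 | starting material
22 | (3R,3aS,6R,7R,8aR)-3a,6-dihydroxy-6,8a-dimethyl-3-(propan-2-yl)decahydroazulen-7-yl 4-methoxybenzoate | COc1ccc(C(=O)O[C@@H]2C[C@@]3(C)CC[C@H](C(C)C)[C@@]3(O)CC[C@@]2(C)O)cc1 | target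

Total step count: 14. Longest linear sequence: 14 steps (from 1).

**Steps most likely to fail**

Step 9. A second hydrogen-atom transfer to the tertiary radical (simple reduction of the ring alkene) may outrun the slow 7-endo closure, and the ring fusion may form with too little cis selectivity. The fallback sets out from 15. Hydroxyl-directed epoxidation of the ring alkene (VO(acac)2, t-BuOOH, CH2Cl2) would give the cis-epoxy alcohol F1. Cp2TiCl (from Cp2TiCl2 and Zn, THF), a trivalent titanium reagent, would open the epoxide homolytically to the same tertiary radical in a medium free of metal hydride. Closure onto the vinyl sulfone would give the 1-hydroxy analogue of 16, triol F2. The extra secondary hydroxyl would be converted into the O-phenyl thiocarbonate F3 (PhOC(S)Cl, pyridine, DMAP) and removed by Barton–McCombie deoxygenation (Bu3SnH, AIBN, toluene, 80 °C), which comes back to the route at 16.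

Step 8. The α-lithiated vinyl sulfone may polymerize or decompose before it adds to the ketone, which is partly masked as its lithium hemiketalate. The fallback sets out from 13. Addition of ethynylmagnesium bromide (THF, 0 °C → rt) would give the propargylic diol F4. Markovnikov hydrothiolation with thiophenol under Pd(OAc)2 catalysis would give the 2-(phenylthio)alkene F5. Chemoselective oxidation at sulfur (H2O2, (NH4)6Mo7O24, EtOH, 0 °C) would give the sulfone, which is 15.

Step 10. Acetylation of the hindered tertiary hydroxyl next to the sulfonyl carbon may stay incomplete, or the ring-fusion carbinol may ionize and eliminate under the Lewis acid. The fallback sets out from 13. Step 8 would be run with an acetic anhydride quench of the dilithium dialkoxide at −78 °C (in-situ acylation as in the classical Julia–Lythgoe protocol), giving the diacetate of 15, diacetate F6. F6 would then be taken through the conditions of step 9, which comes back to the route at 17.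

Further compounds
F1 | step 9 | cis-epoxy alcohol of 15 (2,3-epoxide of the cyclopentene ring, syn to the ring hydroxyl) | C[C@]12O[C@@H]2C[C@H](C(C)C)[C@@]1(O)CCC(C)(O)C(=C)S(=O)(=O)c1ccccc1
F2 | step 9 | (1R,3R,3aS,8aS)-6,8a-dimethyl-7-(phenylsulfonyl)-3-(propan-2-yl)decahydroazulene-1,3a,6-triol (mixture at C6, C7) | O=S(=O)(c1ccccc1)C1C[C@@]2(C)[C@H](O)C[C@H](C(C)C)[C@@]2(O)CCC1(C)O
F3 | step 9 | O-phenyl thiocarbonate of F2 at the C1 hydroxyl | O=S(=O)(c1ccccc1)C1C[C@@]2(C)[C@H](OC(=S)Oc3ccccc3)C[C@H](C(C)C)[C@@]2(O)CCC1(C)O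
F4 | step 8 | (1S,5R)-1-(3-hydroxy-3-methylpent-4-yn-1-yl)-2-methyl-5-(propan-2-yl)cyclopent-2-en-1-ol (both side-chain epimers) | CC1=CC[C@H](C(C)C)[C@@]1(O)CCC(C)(O)C#C
F5 | step 8 | (1S,5R)-1-[3-hydroxy-3-methyl-4-(phenylthio)pent-4-en-1-yl]-2-methyl-5-(propan-2-yl)cyclopent-2-en-1-ol (both side-chain epimers) | CC1=CC[C@H](C(C)C)[C@@]1(O)CCC(C)(O)C(=C)Sc1ccccc1
F6 | step 10 | diacetate of 15 (both tertiary hydroxyls acetylated) | CC1=CC[C@H](C(C)C)[C@@]1(OC(C)=O)CCC(C)(OC(C)=O)C(=C)S(=O)(=O)c1ccccc1
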